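**Retrosynthetic overview**
- (3S,6E)-Nerolidol 1 supplies all fifteen carbons and the C3 carbinol centre; its hydroxyl is masked as silyl ether 2 so that oxygen cannot capture the C7 cation.
- Ring disconnection (the only ring, formed first): the C6–C11 bond and C10–Br of 3 come from a catalyst-controlled bromonium-initiated cation–olefin cyclization of 2, ended by loss of H-8.
- The C8–Br bond and the exocyclic methylene of 4 come from a second Br+ event on 3, an ene-type bromination with allylic transposition under substrate control; desilylation in the same flask gives 5.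
- Nerolidol numbering is used throughout: C3 carbinol, C6–C11 ring carbons, C15 the methyl on C7.

Assumption: (3S,6E)-nerolidol [(+)-trans-nerolidol, natural cabreuva-oil grade] is bought as the single enantiomer, and the hand of the step 2 catalyst is fixed by a pilot run (the two hands give different ring diastereomers).

**Step 1**
Reactants: 1 (3S,6E)-nerolidol
Product: 2 triethyl{[(3S,6E)-3,7,11-trimethyldodeca-1,6,10-trien-3-yl]oxy}silane
Conditions: TESOTf (1.3 equiv), 2,6-lutidine (2 equiv), CH2Cl2, −78 → 0 °C
Reagents that add atoms: triethylsilyl trifluoromethanesulfonate (TESOTf), CC[Si](CC)(CC)OS(=O)(=O)C(F)(F)F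
Why: O-silylation of a tertiary alcohol with a silyl triflate and a hindered pyridine is fast at low temperature, leaves the three alkenes and the C3 centre untouched, and masks the hydroxyl that would otherwise trap the C7 cation as a bicyclic tetrahydropyran in steps 2 and 3.

**Step 2**
Reactants: 2 triethyl{[(3S,6E)-3,7,11-trimethyldodeca-1,6,10-trien-3-yl]oxy}silane
Product: 3 triethyl({(3S)-5-[(1R,5S)-5-bromo-2,6,6-trimethylcyclohex-2-en-1-yl]-3-methylpent-1-en-3-yl}oxy)silane (α-snyderol triethylsilyl ether)
Conditions: 3,3′-bis(2,4,6-triisopropylphenyl)-BINOL N-aryl thiophosphoramide (10 mol%, the enantiomer that gives the (1R,5S) ring of 3), DBDMH (1.1 equiv), PhMe/CH2Cl2 (4:1), −90 °C; aq. Na2S2O3 quench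
Reagents that add atoms: 1,3-dibromo-5,5-dimethylhydantoin (DBDMH), CC1(C)N(Br)C(=O)N(Br)C1=O
Why: Proposed new method: the sulfur Lewis base takes Br+ from DBDMH and delivers it to the Si face of C10 of the most accessible 10,11-alkene, the 6E-alkene attacks C11 anti through a chair transition state (Br and side chain both equatorial, setting 10S and the cis-related C6 centre), and the ion-paired hydantoin anion removes the axial H-8 aligned with the C7 cation to give the endocyclic alkene, with the remote C3 centre leaving the outcome catalyst-controlled; the closest known reaction type is the chiral thiophosphoramide/DBDMH-catalysed enantioselective bromonium polyene cyclization of aryl-terminated geranyl and farnesyl substrates, extended here to an alkene terminator with proton loss.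

**Step 3**
Reactants: 3 triethyl({(3S)-5-[(1R,5S)-5-bromo-2,6,6-trimethylcyclohex-2-en-1-yl]-3-methylpent-1-en-3-yl}oxy)silane
Product: 5 (3S)-5-[(1S,3S,5S)-3,5-dibromo-2,2-dimethyl-6-methylidenecyclohexyl]-3-methylpent-1-en-3-ol, via dibromide silyl ether 4 (not isolated)
Conditions: TBCO (1.05 equiv), CH2Cl2, −40 → 0 °C, dark; then HF·pyridine, THF/pyridine, 0 °C → rt
Reagents that add atoms: 2,4,4,6-tetrabromocyclohexa-2,5-dien-1-one (TBCO), O=C1C(Br)=CC(Br)(Br)C=C1Br
Why: Ionic ene-type allylic bromination with double-bond transposition, in which Br+ adds axially to C8 on the ring face opposite the axial C11 methyl (8S, Br trans to the C6 chain and the C10 bromide) and tribromophenoxide removes a C15 proton anti to the bromonium (H-6 is syn and cannot be lost) to give the exocyclic alkene, after which fluoride cleaves the Si–O bond without touching either C–Br bond.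

**Compound list**
1 | (3S,6E)-nerolidol [(3S,6E)-3,7,11-trimethyldodeca-1,6,10-trien-3-ol] | C=C[C@@](C)(O)CC/C=C(\C)CCC=C(C)C | starting material
2 | triethyl{[(3S,6E)-3,7,11-trimethyldodeca-1,6,10-trien-3-yl]oxy}silane | C=C[C@@](C)(O[Si](CC)(CC)CC)CC/C=C(\C)CCC=C(C)C | intermediate
3 | triethyl({(3S)-5-[(1R,5S)-5-bromo-2,6,6-trimethylcyclohex-2-en-1-yl]-3-methylpent-1-en-3-yl}oxy)silane | C=C[C@@](C)(O[Si](CC)(CC)CC)CC[C@@H]1C(C)=CC[C@H](Br)C1(C)C | intermediate
4 | triethyl({(3S)-5-[(1S,3S,5S)-3,5-dibromo-2,2-dimethyl-6-methylidenecyclohexyl]-3-methylpent-1-en-3-yl}oxy)silane | C=C[C@@](C)(O[Si](CC)(CC)CC)CC[C@@H]1C(=C)[C@@H](Br)C[C@H](Br)C1(C)C | intermediate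
5 | (3S)-5-[(1S,3S,5S)-3,5-dibromo-2,2-dimethyl-6-methylidenecyclohexyl]-3-methylpent-1-en-3-ol | C=C[C@@](C)(O)CC[C@@H]1C(=C)[C@@H](Br)C[C@H](Br)C1(C)C | target

**Totals**
Total step count: 3. Longest linear sequence: 3 steps (1 → 2 → 3 → 5).

**Steps most likely to fail**

Step 2 (highest risk). Catalyst control has not been shown for a substrate that ends in an alkene; the ring diastereomer ratio may be low. Proton loss can also give the exocyclic isomer, which is useless for step 3, and the silyloxy oxygen may still trap the cation. Fallback, setting out from 1 and coming back at 3: the free alcohol 1 is treated with a bromoperoxidase enzyme (chosen for the ring configuration of F1), KBr and H2O2 (slow addition) in pH 6 buffer/EtOH. This enzymatic bromocyclization turns (+)-trans-nerolidol into the snyderols as single diastereomers, in low yield. The endocyclic isomer α-snyderol F1 is separated from its exocyclic isomer and the bicyclic bromo ether on AgNO3-impregnated silica and its ring configuration is checked against natural α-snyderol. Silylation with TESOTf/2,6-lutidine then gives 3.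

Step 3. The ene-type bromination may lose H-6 instead of H-15, the C7 cation may be captured by the silyloxy oxygen, or the axial allylic bromide may ionize during the HF treatment. Fallback, setting out from 3 and coming back at 4: Br2 (1 equiv, CH2Cl2, −78 °C) adds trans-diaxially to the ring alkene to give the 7,8,10-tribromide triethyl({(3S)-3-methyl-5-[(1S,2S,3S,5S)-2,3,5-tribromo-2,6,6-trimethylcyclohexyl]pent-1-en-3-yl}oxy)silane F2, which already carries the axial C8–Br of the target. DBU (CH2Cl2, 0 °C → rt) then removes HBr from the tertiary C7–Br toward the unhindered C15 methyl (E2) to give 4. Compound 4 is desilylated with HF·pyridine buffered with extra pyridine to give 5.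

Step 1. The silylation itself is safe; the risk is that the silyl ether still takes part as an oxygen nucleophile in steps 2 and 3. Fallback, setting out from 1 and coming back at 5: 1 is acetylated (Ac2O, DMAP, Et3N, CH2Cl2) to (3S,6E)-nerolidyl acetate F3, whose ester oxygen is a far poorer nucleophile. The step 2 cyclization then gives α-snyderol acetate F4, and TBCO (without the fluoride stage) gives the dibromo acetate F5. The acetate is removed reductively with i-Bu2AlH (2.2 equiv, CH2Cl2, −78 °C) to give 5.

**Further compounds**
F1 | step 2 | α-snyderol, (3S)-5-[(1R,5S)-5-bromo-2,6,6-trimethylcyclohex-2-en-1-yl]-3-methylpent-1-en-3-ol | C=C[C@@](C)(O)CC[C@@H]1C(C)=CC[C@H](Br)C1(C)C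
F2 | step 3 | triethyl({(3S)-3-methyl-5-[(1S,2S,3S,5S)-2,3,5-tribromo-2,6,6-trimethylcyclohexyl]pent-1-en-3-yl}oxy)silane | C=C[C@@](C)(O[Si](CC)(CC)CC)CC[C@@H]1[C@](C)(Br)[C@@H](Br)C[C@H](Br)C1(C)C
F3 | step 1 | (3S,6E)-nerolidyl acetate, (3S,6E)-3,7,11-trimethyldodeca-1,6,10-trien-3-yl acetate | C=C[C@@](C)(OC(C)=O)CC/C=C(\C)CCC=C(C)C
F4 | step 1 | α-snyderol acetate, (3S)-5-[(1R,5S)-5-bromo-2,6,6-trimethylcyclohex-2-en-1-yl]-3-methylpent-1-en-3-yl acetate | C=C[C@@](C)(OC(C)=O)CC[C@@H]1C(C)=CC[C@H](Br)C1(C)C
F5 | step 1 | (3S)-5-[(1S,3S,5S)-3,5-dibromo-2,2-dimethyl-6-methylidenecyclohexyl]-3-methylpent-1-en-3-yl acetate | C=C[C@@](C)(OC(C)=O)CC[C@@H]1C(=C)[C@@H](Br)C[C@H](Br)C1(C)C
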